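**Upper bound.** If each reagent molecule in the flask found starting material, 1.00 equiv of reagent would convert the whole charge. The spring run is this same flask, followed to 6.00 min; the dusk run had 0.50 equiv.

the same everywhere: starting material 0.50 mM

|  | reagent | remark | time |
|---|---|---|---|
| spring | 1 equiv | the very flask that is asked about, followed so far |  |
| dusk | 0.50 equiv | run made earlier |  |
| flask | 1.00 equiv |  | 15 min |

- spring (time / min: starting material / %, mono adduct / %): 0.833: 90.3, 9.3; 1.50: 89.8, 10.5; 2.50: 87.7, 11.2; 3.00: 87.8, 11.9; 4.00: 87.0, 12.4; 5.00: 87.3, 14.3; 6.00: 87.2, 13.3
- dusk (time / min: starting material / %, mono adduct / %): 1.33: 91.3, 7.7; 2.00: 90.5, 9.4; 3.00: 90.7, 9.8; 4.00: 90.0, 10.1; 6.00: 90.5, 11.2; 10.0: 89.1, 11.1; 15.0: 88.7, 11.4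

(scatter of a reading: 0.5 percentage points)

* starting material at 15 min, in percent of the starting material charged
* mono adduct at 15 min, in percent of the starting material charged
* bis adduct at 15 min, in percent of the starting material charged
* triple product at 15 min, in percent of the starting material charged

**The fork.** At 6.00 min, the spring run reads 13.3% mono adduct and the dusk run 11.2%, with twice the reagent in spring. Their difference, 2.1 percentage points, is the doubling gain, the mono adduct gained on doubling the reagent charge at equal time and equal starting material; it is a reading from one pair of scattered values, and this reckoning assumes it for each further doubling. By these readings, a reagent molecule's chance of reaching starting material was lower in the spring run than in the dusk run. The reagent not found in mono adduct does not show as further adduct at that time: in the spring run, starting material and mono adduct sum to 100%, so bis adduct and triple product do not stand out from the scatter of 0.5 points.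

**Tighter bracket.** This reckoning takes the spring reading of 13.3% as an estimated floor for mono adduct in the flask. Adding the dusk run's rise from 4.00 min to 15.0 min gives an estimated ceiling of 14.6%. Inside it, the dusk run's last reading plus one doubling gain gives 13.5% mono adduct, which, if bis adduct and triple product stay within the scatter, leaves 86.5% starting material.

**The forecast.** On the ground that “the burst size hardly depends on reagent”, the forecast gave 85.8% starting material, 13.8% mono adduct, 0.4% bis adduct and 0.03% triple product, its mono adduct above this reckoning's figure but inside the bracket.

**The result.** The flask gives 86.4% starting material, 13.6% mono adduct, 0.0218% bis adduct and 0% triple product.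

    reagent + mono adduct → bis adduct (k = 0.590 M⁻¹ s⁻¹)
    triple product → over-reaction product (k = 0.0170 s⁻¹)
    reagent + bis adduct → triple product (k = 15.0 M⁻¹ s⁻¹)
    2 reagent → self-condensation product (k = 400 M⁻¹ s⁻¹)
    reagent ⇌ dormant form (K = 0.460, k = 0.0230 s⁻¹)
    reagent + triple product → tetra adduct (k = 20.0 M⁻¹ s⁻¹)
    starting material + reagent → mono adduct (k = 27.0 M⁻¹ s⁻¹)

At the start, reagent is used by self-condensation 30 times as fast as by the making of mono adduct. Against this result, one doubling gain is 15.4% of the flask's mono adduct.

**Second flask.** A neighbour charged with 4.00 equiv of reagent lies 2.00 doublings above the flask, so the gain gives 17.8% mono adduct. The neighbour computes to 18.8%, more than reckoned, with reagent, the limiting reagent, at 0% of its charge.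

Readings and results are calculated with constants of no real substance; noise was put on by code.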